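**Remarks on the chemistry (assumptions and design choices)**

- C4 of the target is R (CIP order C4a > ring B ipso carbon > C3 > H). The same spatial arrangement is also R in the indanone 14 and the protected lactone 15.
- Assumption: (R)-BINAP is taken, by analogy with simple 3-substituted indanones, to give (R)-C4. The sense must be confirmed on the first run, and (S)-BINAP is the direct remedy if it proves opposite.
- All three phenols are carried as triisopropylsilyl ethers. A single, bulkier silyl type stands up better to the aqueous base of the couplings and to the Lewis acid of the oxygen insertion, and comes off in one operation.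
- The leaving group on C4a is a triflate made from a phenol that first directs iodination to C5. Ring A therefore comes from an unsymmetrical salicylaldehyde. A symmetric bromo-dialdehyde entry was not adopted, because its one-fold olefination is statistical and its two-fold benzylic oxidation would have to be run on an electron-rich silyl aryl ether.
- The rhodium catalyst is used as its tetrafluoroborate, not as a perchlorate.

## Structural features

The target is a 3,4-dihydrocoumarin: benzo ring A is fused through C4a and C8a to a six-membered lactone (O1, C2, C3, C4). C4 carries ring B (4-hydroxy-3-methoxyphenyl), C5 carries ring C (the same guaiacyl unit) through an E-ethene bridge, and C7 carries a free hydroxyl, so ring A is 1,2,3,5-tetrasubstituted with C4a and C5 as adjacent substituted positions. C4 is the only stereocenter; it has no stereogenic neighbour, so its configuration must come from a reagent or catalyst, and it is doubly benzylic and wedged between the lactone ring and the C5 styryl group. The fragile groups are the aryl ester of the lactone (opened by base and nucleophiles), the three phenols (two of them easily oxidised guaiacols) and the electron-rich E-stilbene (electrophilic oxidants, strong acid, light). The difficulty is twofold: setting C4 enantioselectively beside a fully substituted ortho position, and placing an oxygen on C8a without an oxidation that attacks the stilbene. The key step uses the fact that, once O1 is removed, the acyl carbon C2 sits on C8a, ortho to C4a which carries C4. The lactone is then a ring-expanded 3-arylindan-1-one whose C2–C3 bond can be made from a formyl C–H bond on C8a and a 1-arylvinyl group (C4=C3) on C4a, with hydrogen delivered to C4.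

## Logic of the disconnections

The three phenolic O–H bonds of 16 are replaced by O–Si bonds, giving 15. Free phenols would interfere with every base, palladium catalyst and Lewis acid used earlier, and three identical silyl groups can be removed together. Nothing is gained in skeleton; the gain is one uniform protecting layer. The forward step must cleave three aryl silyl ethers without opening the aryl ester of the lactone.

O1 is excised from 15: the O1–C8a and O1–C2 bonds are cut and C2 is joined to C8a, giving 14. The five-membered aryl ketone is the product type of a catalytic asymmetric C–C bond formation, which the lactone is not. The gain is that the C8a oxygen becomes a ring expansion with a predictable migrating group. The forward step must insert oxygen on the aryl side only, spare the stilbene and the silyl ethers, and leave C4 untouched.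

The C2–C3 bond of 14 is cut and the C4 hydrogen is returned to C2 as a formyl hydrogen, giving 13. This is the one bond whose formation from an aldehyde and an alkene creates C4 at the same time. The gain is the loss of a ring and of the only stereocenter: 13 is achiral. The forward step must select one face of a 1,1-diarylethene flanked by two ortho substituents and must outrun decarbonylation.

The C4a–C4 aryl–alkenyl bond of 13 is cut, giving 7 and 12. This is the most convergent cut: ring B with C3 and C4 is separated from rings A and C, and the halves are of similar size. The forward coupling must occur at an aryl carbon with two ortho substituents, with a 1,1-disubstituted alkenyl partner, and without harming the aldehyde.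

The S–O bond of 7 is cut to give 6, and the C5–alkenyl bond of 6 is then cut to give 5 and 2. The C4a hydroxyl is kept free until this point because it fixes where the halogen enters in 5; only afterwards does it become the leaving group. The gain is a ring A block whose three carbon-bearing positions are differentiated without a statistical step. The forward alkene arylation must be linear and E-selective and must tolerate a free ortho hydroxyl.

The C–I bond of 5 and then the O–Si bond of 4 are cut, leading to 3. Both cuts remove one heteroatom substituent from a commercial arene. The forward iodination must go ortho to the free hydroxyl, and the silylation must distinguish the two hydroxyls of 3.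

The C–B bond of 12, the enol C–O bond of 11 (formed through 10) and the O–Si bond of 9 are cut in turn, leading to 8. The methyl ketone of 8 already holds C3 and C4 at the right oxidation level for an alkenyl nucleophile. The forward steps require a single enolisation site and a borylation that does not homocouple.

The O–Si bond of 2 is cut, leading to 1, which already contains ring C and both alkene carbons. The forward step is a plain silylation.

## Other disconnections considered

Alternative 1: The cut runs through ring A at C5–C6 and C4a–C8a. In the forward step the acyclic ketone A1 (correctly an enynone, with one alkyne and one alkene; the alkyne carbons become C4a and C5) takes up the doubly silyloxylated methoxydiene A2 in a Diels–Alder reaction. Polarity matching sends the unsubstituted diene terminus to the styryl-bearing alkyne carbon, and loss of the methoxy group with desilylation aromatises the adduct to the benzophenone A3.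
- In its favour: ring A is assembled with all four substituents in place from acyclic pieces, and the C8a oxygen is present from the start. No oxygen has to be inserted later beside an electron-rich stilbene, and on this point the alternative is better than the chosen plan.
- Against it here: A3 carries C4 as a ketone. C2 and C3 must still be added, for instance by olefination–lactonisation to the 4-arylcoumarin A4. The stereocenter must then be made by an enantioselective conjugate reduction of a C3=C4 bond that is twisted by the C5 styryl group and must be told apart from the stilbene. The diene may also add in a Michael sense to the styryl terminus of A1, and the two free phenols of A3 must be distinguished.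
- Comparison: structurally it builds ring A (two bonds) and leaves the lactone ring and C4 to later steps, whereas step 10 closes the ring and sets C4 in one event. Mechanistically it is a metal-free pericyclic–elimination cascade that is stereochemically silent, against a catalyst-controlled organometallic step. In step count the two are estimated to be about equal (ten to twelve operations). The alternative is weaker in how late and how indirectly C4 is controlled.

Alternative 2: The cut removes the styryl carbon from C5 and opens ring A at C5–C6. In the forward step the styryllithium A6 adds to the lactone carbonyl of the bicyclic pyranone A5, which already holds C4 and the acetal-protected oxygen ring. The ring-opened keto dienolate closes ring A by aldol attack of the former methyl carbon on the new C5 ketone, and dehydration gives the phenol A7.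
- In its favour: C4 is installed at the outset by a conjugate addition of a type for which amine-catalysed enantiocontrol is well developed. The O1–C8a bond exists from the start, and the styryl group arrives as a complete, geometrically defined unit. In convergence and in the early setting of C4 the alternative is better than the chosen plan, and in step count it is at least its equal (estimated nine to eleven operations).
- Against it here: the organolithium must attack the lactone carbonyl and not the ring position usually attacked by carbon nucleophiles in pyranone ring transformations, and must stop after one addition. A second strong base must then make the methyl carbanion, which must prefer 1,2-addition to a styryl ketone over Michael addition. A7 still needs acetal hydrolysis, lactol oxidation in the presence of a free phenol and a stilbene, and acidic removal of the MOM groups.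
- Comparison: structurally it forms ring A and the C5–styryl bond together and never needs an oxygen insertion. Mechanistically it rests on a polar cascade with several branching points and less close precedent than step 10, whose risks are concentrated in one well-studied catalytic cycle. It is shorter on paper but more exposed to course changes in the key step.

Alternative 3: The cut opens ring A at C4a–C5 and the lactone at O1–C2. In the forward step aqueous base converts the open-chain triketo ester A8 into its C4a enolate, which closes ring A on the C5 ketone. Dehydration and enolisation aromatise the ring, and acidification lactonises the new C8a hydroxyl with the C2 carboxyl to give A9.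
- In its favour: both rings form in one flask without a metal, the C7 and C8a oxygens come from carbonyl groups already in the chain, and only the MOM groups remain to be removed. In redox economy and in the number of steps after the key step (one) the alternative is better than the chosen plan.
- Against it here: A8 must be made as a single enantiomer by a separate asymmetric step and then carried through polyanion acylations. It is a mixture of tautomers prone to O-cyclisation to pyranones and to conjugate addition at the styryl ketone (a flavanone-type closure). Its doubly activated C8 methylene can attack the ester in a Dieckmann-type closure unless the ester is saponified first. C4 lies β to the ester and to the C8a ketone, so retro-Michael loss of configuration in base before aromatisation is possible. The nucleophile must be the hindered C4a carbon.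
- Comparison: structurally it is the most direct, with two rings and two bonds in one step and the stereocenter imported. Mechanistically it depends on steering a polyketone among several closure modes, where the chosen plan keeps every step within a defined reaction class. It is the equal of the chosen plan in that neither sets C4 by substrate control, and the shorter of the two if A8 can be reached in a few steps, which is the uncertain part.

Key step: step 10

## Route

Step 1
Reactants: 1 2-methoxy-4-vinylphenol
Product: 2 triisopropyl(2-methoxy-4-vinylphenoxy)silane
Conditions: TIPSCl (1.1 equiv), imidazole (2.2 equiv), DMF, 0 °C to rt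
Reagents that add atoms: chlorotriisopropylsilane, CC(C)[Si](Cl)(C(C)C)C(C)C
Why: Imidazole-promoted silylation of a phenol; the silyl ether also removes the polymerisation-prone free vinylphenol.

Step 2
Reactants: 3 2,5-dihydroxybenzaldehyde
Product: 4 2-hydroxy-5-(triisopropylsilyloxy)benzaldehyde
Conditions: TIPSCl (1.05 equiv), imidazole (2 equiv), CH2Cl2, 0 °C
Reagents that add atoms: chlorotriisopropylsilane, CC(C)[Si](Cl)(C(C)C)C(C)C
Why: Chemoselective silylation: the C2 hydroxyl is hydrogen-bonded to and flanked by the formyl group, so the bulky silyl chloride should take the free C5 hydroxyl; any ortho silyl ether formed is labile and lost on work-up.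

Step 3
Reactants: 4 2-hydroxy-5-(triisopropylsilyloxy)benzaldehyde
Product: 5 2-hydroxy-3-iodo-5-(triisopropylsilyloxy)benzaldehyde
Conditions: NIS (1.05 equiv), TsOH·H2O (10 mol%), MeCN, 0 °C to rt, dark
Reagents that add atoms: N-iodosuccinimide, O=C1CCC(=O)N1I
Why: Electrophilic aromatic iodination ortho to the free phenol; the para position is occupied, C3 is also meta to the formyl group, and the positions beside the silyloxy group are shielded and not activated by the hydroxyl.

Step 4
Reactants: 5 2-hydroxy-3-iodo-5-(triisopropylsilyloxy)benzaldehyde; 2 triisopropyl(2-methoxy-4-vinylphenoxy)silane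
Product: 6 2-hydroxy-3-{(E)-2-[3-methoxy-4-(triisopropylsilyloxy)phenyl]vinyl}-5-(triisopropylsilyloxy)benzaldehyde
Conditions: Pd(OAc)2 (5 mol%), P(o-tol)3 (10 mol%), Et3N (3 equiv), DMF, 90 °C
Reagents that add atoms: none
Why: Mizoroki–Heck reaction of an aryl iodide with a styrene by the neutral pathway; syn insertion at the terminal carbon and syn β-hydride elimination should give the linear E-stilbene, and ortho-hydroxy aryl iodides are competent partners under amine base, which also spares the silyl ethers.

Step 5
Reactants: 6 2-hydroxy-3-{(E)-2-[3-methoxy-4-(triisopropylsilyloxy)phenyl]vinyl}-5-(triisopropylsilyloxy)benzaldehyde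
Product: 7 2-formyl-6-{(E)-2-[3-methoxy-4-(triisopropylsilyloxy)phenyl]vinyl}-4-(triisopropylsilyloxy)phenyl trifluoromethanesulfonate
Conditions: Tf2O (1.2 equiv), pyridine (3 equiv), CH2Cl2, −20 to 0 °C
Reagents that add atoms: trifluoromethanesulfonic anhydride, O=S(=O)(OS(=O)(=O)C(F)(F)F)C(F)(F)F
Why: O-Sulfonylation of an acidic salicylaldehyde-type phenol; it turns the directing hydroxyl on C4a into a leaving group activated for oxidative addition by the ortho formyl group.

Step 6
Reactants: 8 acetovanillone
Product: 9 1-[3-methoxy-4-(triisopropylsilyloxy)phenyl]ethanone
Conditions: TIPSCl (1.1 equiv), imidazole (2.2 equiv), DMF, rt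
Reagents that add atoms: chlorotriisopropylsilane, CC(C)[Si](Cl)(C(C)C)C(C)C
Why: Imidazole-promoted silylation of a phenol; the ketone is inert.

Step 7
Reactants: 9 1-[3-methoxy-4-(triisopropylsilyloxy)phenyl]ethanone
Product: 11 1-[3-methoxy-4-(triisopropylsilyloxy)phenyl]vinyl trifluoromethanesulfonate, via potassium enolate 10 (not isolated)
Conditions: KN(SiMe3)2 (1.1 equiv), THF, −78 °C; PhNTf2 (1.15 equiv), −78 to 0 °C; chromatography on Et3N-deactivated silica
Reagents that add atoms: N-phenylbis(trifluoromethanesulfonimide), O=S(=O)(N(c1ccccc1)S(=O)(=O)C(F)(F)F)C(F)(F)F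
Why: Deprotonation of a methyl ketone with one enolisable site and O-triflation of the potassium enolate gives a single enol triflate; buffered purification allows for the acid lability of electron-rich 1-arylvinyl triflates.

Step 8
Reactants: 11 1-[3-methoxy-4-(triisopropylsilyloxy)phenyl]vinyl trifluoromethanesulfonate
Product: 12 2-{1-[3-methoxy-4-(triisopropylsilyloxy)phenyl]vinyl}-4,4,5,5-tetramethyl-1,3,2-dioxaborolane
Conditions: B2pin2 (1.1 equiv), PdCl2(PPh3)2 (3 mol%), PPh3 (6 mol%), KOPh (1.5 equiv), toluene, 50 °C
Reagents that add atoms: bis(pinacolato)diboron, CC1(C)OB(B2OC(C)(C)C(C)(C)O2)OC1(C)C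
Why: Miyaura borylation of an alkenyl triflate; the weak phenoxide base activates the diboron without promoting Suzuki homocoupling of the product with unreacted triflate.

Step 9
Reactants: 7 2-formyl-6-{(E)-2-[3-methoxy-4-(triisopropylsilyloxy)phenyl]vinyl}-4-(triisopropylsilyloxy)phenyl trifluoromethanesulfonate; 12 2-{1-[3-methoxy-4-(triisopropylsilyloxy)phenyl]vinyl}-4,4,5,5-tetramethyl-1,3,2-dioxaborolane
Product: 13 2-{1-[3-methoxy-4-(triisopropylsilyloxy)phenyl]vinyl}-3-{(E)-2-[3-methoxy-4-(triisopropylsilyloxy)phenyl]vinyl}-5-(triisopropylsilyloxy)benzaldehyde
Conditions: Pd(OAc)2 (5 mol%), SPhos (10 mol%), K3PO4 (3 equiv), toluene/H2O 10:1, 60 °C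
Reagents that add atoms: none
Why: Suzuki–Miyaura coupling; the ortho formyl group speeds oxidative addition of the triflate, and the dialkylbiarylphosphine is chosen for transmetalation and reductive elimination at a doubly ortho-substituted aryl palladium with a 1,1-disubstituted alkenyl partner; phosphate at 60 °C should leave the triisopropylsilyl ethers and the aldehyde intact.

Step 10
Reactants: 13 2-{1-[3-methoxy-4-(triisopropylsilyloxy)phenyl]vinyl}-3-{(E)-2-[3-methoxy-4-(triisopropylsilyloxy)phenyl]vinyl}-5-(triisopropylsilyloxy)benzaldehyde
Product: 14 (R)-3-[3-methoxy-4-(triisopropylsilyloxy)phenyl]-4-{(E)-2-[3-methoxy-4-(triisopropylsilyloxy)phenyl]vinyl}-6-(triisopropylsilyloxy)indan-1-one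
Conditions: [Rh(nbd)((R)-BINAP)]BF4 (5 mol%), H2 then Ar purge, CH2Cl2, rt
Reagents that add atoms: none
Why: The cationic monovalent rhodium bisphosphine, freed of its diene by hydrogenation, adds oxidatively to the formyl C–H bond of 13 while the neighbouring 1-arylvinyl group chelates; the trivalent acyl rhodium hydride transfers hydride to the aryl-bearing alkene carbon C4 and binds C3, giving a six-membered rhodacycle, and C(acyl)–C(sp3) reductive elimination forms C2–C3 and releases 14. The closest known reaction type is the rhodium–BINAP-catalysed enantioselective intramolecular hydroacylation of 2-(1-substituted vinyl)benzaldehydes to 3-substituted indan-1-ones. The five-membered ketone ring closes in a formal 5-endo-trig mode, possible because the bond is made by reductive elimination from the metallacycle and not by direct attack on the alkene. C4 is set by the catalyst alone: the chiral array of P-phenyl groups of (R)-BINAP selects which face of the prochiral 1,1-diarylethene receives the hydride, the ligand antipode being chosen on the assumption stated in the remarks. Regioselectivity (hydrogen to C4, rhodium to C3) is secured by ring size, since the reverse addition could only lead to a strained four-membered ketone and is reversible. Chemoselectivity is secured by position: the stilbene double bond is meta to the formyl group, cannot reach the acyl rhodium hydride, and has no allylic hydrogen to isomerise. Decarbonylation should be held back by the chelating ortho alkene and the non-coordinating counter-ion, which keep a site open for fast insertion.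

Step 11
Reactants: 14 (R)-3-[3-methoxy-4-(triisopropylsilyloxy)phenyl]-4-{(E)-2-[3-methoxy-4-(triisopropylsilyloxy)phenyl]vinyl}-6-(triisopropylsilyloxy)indan-1-one
Product: 15 (R)-4-[3-methoxy-4-(triisopropylsilyloxy)phenyl]-5-{(E)-2-[3-methoxy-4-(triisopropylsilyloxy)phenyl]vinyl}-7-(triisopropylsilyloxy)chroman-2-one
Conditions: Me3SiOOSiMe3 (3 equiv), SnCl4 (30 mol%), trans-1,2-diaminocyclohexane (30 mol%), 4 Å MS, CH2Cl2, 0 °C to rt
Reagents that add atoms: bis(trimethylsilyl) peroxide, C[Si](C)(C)OO[Si](C)(C)C
Why: Baeyer–Villiger oxidation: the Lewis-acid-activated ketone adds the silyl peroxide, and in the silylated Criegee adduct the aryl carbon C8a migrates in preference to the primary C3 methylene, as expected for indan-1-ones, so that O1 enters between C2 and C8a. The silyl peroxide is a nucleophilic oxidant with no ability to transfer oxygen to alkenes, so the stilbene should survive; C4 is not at the migrating centre and keeps its configuration.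

Step 12
Reactants: 15 (R)-4-[3-methoxy-4-(triisopropylsilyloxy)phenyl]-5-{(E)-2-[3-methoxy-4-(triisopropylsilyloxy)phenyl]vinyl}-7-(triisopropylsilyloxy)chroman-2-one
Product: 16 (R)-7-hydroxy-4-(4-hydroxy-3-methoxyphenyl)-5-[(E)-2-(4-hydroxy-3-methoxyphenyl)vinyl]chroman-2-one (CNP0277187.1)
Conditions: Bu4NF (3.6 equiv), AcOH (4 equiv), THF, 0 °C to rt; pH 4 aqueous work-up
Reagents that add atoms: none
Why: Fluoride cleavage of three aryl Si–O bonds; acetic acid buffers fluoride and the phenoxides so that the aryl ester of the lactone should not be opened, and the mildly acidic work-up recloses any hydroxy acid that does form.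

## Compound list

1 | 2-methoxy-4-vinylphenol | C=Cc1ccc(O)c(OC)c1 | starting material
2 | triisopropyl(2-methoxy-4-vinylphenoxy)silane | C=Cc1ccc(O[Si](C(C)C)(C(C)C)C(C)C)c(OC)c1 | intermediate
3 | 2,5-dihydroxybenzaldehyde | O=Cc1cc(O)ccc1O | starting material
4 | 2-hydroxy-5-(triisopropylsilyloxy)benzaldehyde | O=Cc1cc(O[Si](C(C)C)(C(C)C)C(C)C)ccc1O | intermediate
5 | 2-hydroxy-3-iodo-5-(triisopropylsilyloxy)benzaldehyde | O=Cc1cc(O[Si](C(C)C)(C(C)C)C(C)C)cc(I)c1O | intermediate
6 | 2-hydroxy-3-{(E)-2-[3-methoxy-4-(triisopropylsilyloxy)phenyl]vinyl}-5-(triisopropylsilyloxy)benzaldehyde | O=Cc1cc(O[Si](C(C)C)(C(C)C)C(C)C)cc(/C=C/c2ccc(O[Si](C(C)C)(C(C)C)C(C)C)c(OC)c2)c1O | intermediate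
7 | 2-formyl-6-{(E)-2-[3-methoxy-4-(triisopropylsilyloxy)phenyl]vinyl}-4-(triisopropylsilyloxy)phenyl trifluoromethanesulfonate | O=Cc1cc(O[Si](C(C)C)(C(C)C)C(C)C)cc(/C=C/c2ccc(O[Si](C(C)C)(C(C)C)C(C)C)c(OC)c2)c1OS(=O)(=O)C(F)(F)F | intermediate
8 | acetovanillone, 1-(4-hydroxy-3-methoxyphenyl)ethanone | CC(=O)c1ccc(O)c(OC)c1 | starting material
9 | 1-[3-methoxy-4-(triisopropylsilyloxy)phenyl]ethanone | CC(=O)c1ccc(O[Si](C(C)C)(C(C)C)C(C)C)c(OC)c1 | intermediate
10 | potassium 1-[3-methoxy-4-(triisopropylsilyloxy)phenyl]ethenolate | [K+].[O-]C(=C)c1ccc(O[Si](C(C)C)(C(C)C)C(C)C)c(OC)c1 | intermediate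
11 | 1-[3-methoxy-4-(triisopropylsilyloxy)phenyl]vinyl trifluoromethanesulfonate | C=C(OS(=O)(=O)C(F)(F)F)c1ccc(O[Si](C(C)C)(C(C)C)C(C)C)c(OC)c1 | intermediate
12 | 2-{1-[3-methoxy-4-(triisopropylsilyloxy)phenyl]vinyl}-4,4,5,5-tetramethyl-1,3,2-dioxaborolane | C=C(B1OC(C)(C)C(C)(C)O1)c1ccc(O[Si](C(C)C)(C(C)C)C(C)C)c(OC)c1 | intermediate
13 | 2-{1-[3-methoxy-4-(triisopropylsilyloxy)phenyl]vinyl}-3-{(E)-2-[3-methoxy-4-(triisopropylsilyloxy)phenyl]vinyl}-5-(triisopropylsilyloxy)benzaldehyde | O=Cc1cc(O[Si](C(C)C)(C(C)C)C(C)C)cc(/C=C/c2ccc(O[Si](C(C)C)(C(C)C)C(C)C)c(OC)c2)c1C(=C)c1ccc(O[Si](C(C)C)(C(C)C)C(C)C)c(OC)c1 | intermediate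
14 | (R)-3-[3-methoxy-4-(triisopropylsilyloxy)phenyl]-4-{(E)-2-[3-methoxy-4-(triisopropylsilyloxy)phenyl]vinyl}-6-(triisopropylsilyloxy)indan-1-one | COc1cc(/C=C/c2cc(O[Si](C(C)C)(C(C)C)C(C)C)cc3c2[C@@H](c2ccc(O[Si](C(C)C)(C(C)C)C(C)C)c(OC)c2)CC3=O)ccc1O[Si](C(C)C)(C(C)C)C(C)C | intermediate
15 | (R)-4-[3-methoxy-4-(triisopropylsilyloxy)phenyl]-5-{(E)-2-[3-methoxy-4-(triisopropylsilyloxy)phenyl]vinyl}-7-(triisopropylsilyloxy)chroman-2-one | COc1cc(/C=C/c2cc(O[Si](C(C)C)(C(C)C)C(C)C)cc3c2[C@@H](c2ccc(O[Si](C(C)C)(C(C)C)C(C)C)c(OC)c2)CC(=O)O3)ccc1O[Si](C(C)C)(C(C)C)C(C)C | intermediate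
16 | (R)-7-hydroxy-4-(4-hydroxy-3-methoxyphenyl)-5-[(E)-2-(4-hydroxy-3-methoxyphenyl)vinyl]chroman-2-one | COc1cc(/C=C/c2cc(O)cc3c2[C@@H](c2ccc(O)c(OC)c2)CC(=O)O3)ccc1O | target

## Step count and risk

Total step count: 12. Longest linear sequence: 8 steps (steps 2, 3, 4, 5, 9, 10, 11, 12, from 3 to 16).

Least certain steps:

Step 10 (key step). The most likely failure is poor enantioface discrimination in the hydride transfer, because the C5 styryl group and the formyl group together twist the 1,1-diarylethene and crowd the rhodacycle; slow insertion would also give decarbonylation more time. Fallback, setting out from 13 and returning to 14: the ring is closed without asking for induction, using the achiral complex [Rh(nbd)(dppe)]BF4 (activated with H2), to give the racemic indanone F1. Dehydrogenation with 2-iodoxybenzoic acid in DMSO/fluorobenzene at 70 °C removes the stereocenter and gives the 3-arylinden-1-one F2. A copper hydride conjugate reduction (Cu(OAc)2, DTBM-SEGPHOS of the required handedness, polymethylhydrosiloxane, t-BuOH, toluene) then sets C4 and returns 14. The stereo-determining event is thus moved from a migratory insertion in a crowded metallacycle to hydride delivery to a planar β-aryl cyclopentenone, a known substrate type for that reduction; the unactivated stilbene should not be reduced.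

Step 11. The most likely failure is slow addition of the silyl peroxide to a conjugated, hindered aryl ketone whose migrating carbon has no ortho or para donor, so that Lewis-acid cleavage of Si–O bonds or cationic reactions of the stilbene overtake the oxygen insertion. Stronger peracids are not a simple substitute because they would epoxidise the stilbene. Fallback, setting out from 14 and returning to 15: the alkene is masked and restored.
- Catalytic OsO4 with N-methylmorpholine N-oxide gives the syn-diol F3 (two diastereomers, of no consequence).
- 2,2-Dimethoxypropane with pyridinium tosylate gives the acetonide F4.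
- A classical peracid Baeyer–Villiger oxidation (mCPBA with NaHCO3, or buffered CF3CO3H with Na2HPO4) gives the lactone acetonide F5.
- Aqueous acetic acid gives the lactone diol F6.
- 1,1'-Thiocarbonyldiimidazole gives the cyclic thionocarbonate F7.
- Corey–Winter olefination with 1,3-dimethyl-2-phenyl-1,3,2-diazaphospholidine at 40 °C returns 15.

Because dihydroxylation and the olefination are both syn-stereospecific, the E geometry should be recovered.

Step 9. The most likely failure is slow transmetalation at the doubly ortho-substituted aryl palladium, which would let hydrolysis of the triflate S–O bond and protodeboronation of the 1-arylvinylboronate take over. Fallback, setting out from 7 and 11 and returning to 13: the polarity is reversed. Borylation of 7 (B2pin2, PdCl2(dppf), KOAc, dioxane, 80 °C) gives the ortho-formyl arylboronate F8, which is coupled with the enol triflate 11 (Pd(PPh3)4, K3PO4, dioxane/H2O, 60 °C). The hindered partner then enters as the nucleophile and the fast-reacting alkenyl triflate as the electrophile, the usual way of making 2-(1-substituted vinyl)benzaldehydes.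

Step 4. The most likely failure is leakage of the insertion to the internal alkene carbon with the electron-rich styrene, giving a branched 1,1-diaryl alkene, or retardation by the ortho phenoxide. Fallback, setting out from 2 and 5 and returning to 6: the geometry and connectivity are fixed beforehand in the nucleophile. Cross-metathesis of 2 with 4,4,5,5-tetramethyl-2-vinyl-1,3,2-dioxaborolane (second-generation Grubbs catalyst, CH2Cl2, 40 °C) gives the (E)-styrylboronate F9. Suzuki–Miyaura coupling of F9 with 5 (PdCl2(dppf), K3PO4, dioxane/H2O, 60 °C) then gives 6.

## Further compounds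

F1 | step 10 | racemic 3-[3-methoxy-4-(triisopropylsilyloxy)phenyl]-4-{(E)-2-[3-methoxy-4-(triisopropylsilyloxy)phenyl]vinyl}-6-(triisopropylsilyloxy)indan-1-one | COc1cc(/C=C/c2cc(O[Si](C(C)C)(C(C)C)C(C)C)cc3c2C(c2ccc(O[Si](C(C)C)(C(C)C)C(C)C)c(OC)c2)CC3=O)ccc1O[Si](C(C)C)(C(C)C)C(C)C
F2 | step 10 | 3-[3-methoxy-4-(triisopropylsilyloxy)phenyl]-4-{(E)-2-[3-methoxy-4-(triisopropylsilyloxy)phenyl]vinyl}-6-(triisopropylsilyloxy)inden-1-one | COc1cc(/C=C/c2cc(O[Si](C(C)C)(C(C)C)C(C)C)cc3c2C(c2ccc(O[Si](C(C)C)(C(C)C)C(C)C)c(OC)c2)=CC3=O)ccc1O[Si](C(C)C)(C(C)C)C(C)C
F3 | step 11 | (R)-indan-1-one 14 with the stilbene as syn-1,2-diol, two diastereomers | COc1cc(C(O)C(O)c2cc(O[Si](C(C)C)(C(C)C)C(C)C)cc3c2[C@@H](c2ccc(O[Si](C(C)C)(C(C)C)C(C)C)c(OC)c2)CC3=O)ccc1O[Si](C(C)C)(C(C)C)C(C)C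
F4 | step 11 | acetonide of the diol F3 | COc1cc(C2OC(C)(C)OC2c2cc(O[Si](C(C)C)(C(C)C)C(C)C)cc3c2[C@@H](c2ccc(O[Si](C(C)C)(C(C)C)C(C)C)c(OC)c2)CC3=O)ccc1O[Si](C(C)C)(C(C)C)C(C)C
F5 | step 11 | (R)-chroman-2-one with the stilbene as diol acetonide | COc1cc(C2OC(C)(C)OC2c2cc(O[Si](C(C)C)(C(C)C)C(C)C)cc3c2[C@@H](c2ccc(O[Si](C(C)C)(C(C)C)C(C)C)c(OC)c2)CC(=O)O3)ccc1O[Si](C(C)C)(C(C)C)C(C)C
F6 | step 11 | (R)-chroman-2-one with the stilbene as syn-1,2-diol | COc1cc(C(O)C(O)c2cc(O[Si](C(C)C)(C(C)C)C(C)C)cc3c2[C@@H](c2ccc(O[Si](C(C)C)(C(C)C)C(C)C)c(OC)c2)CC(=O)O3)ccc1O[Si](C(C)C)(C(C)C)C(C)C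
F7 | step 11 | cyclic thionocarbonate of the diol F6 | COc1cc(C2OC(=S)OC2c2cc(O[Si](C(C)C)(C(C)C)C(C)C)cc3c2[C@@H](c2ccc(O[Si](C(C)C)(C(C)C)C(C)C)c(OC)c2)CC(=O)O3)ccc1O[Si](C(C)C)(C(C)C)C(C)C
F8 | step 9 | 3-{(E)-2-[3-methoxy-4-(triisopropylsilyloxy)phenyl]vinyl}-2-(4,4,5,5-tetramethyl-1,3,2-dioxaborolan-2-yl)-5-(triisopropylsilyloxy)benzaldehyde | O=Cc1cc(O[Si](C(C)C)(C(C)C)C(C)C)cc(/C=C/c2ccc(O[Si](C(C)C)(C(C)C)C(C)C)c(OC)c2)c1B1OC(C)(C)C(C)(C)O1
F9 | step 4 | 2-{(E)-2-[3-methoxy-4-(triisopropylsilyloxy)phenyl]vinyl}-4,4,5,5-tetramethyl-1,3,2-dioxaborolane | COc1cc(/C=C/B2OC(C)(C)C(C)(C)O2)ccc1O[Si](C(C)C)(C(C)C)C(C)C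
A1 | alternative 1 | (E)-1,5-bis[3-methoxy-4-(methoxymethoxy)phenyl]pent-4-en-2-yn-1-one | O=C(C#C/C=C/c1ccc(OCOC)c(OC)c1)c1ccc(OCOC)c(OC)c1
A2 | alternative 1 | 1-methoxy-1,3-bis(trimethylsilyloxy)buta-1,3-diene | COC(O[Si](C)(C)C)=CC(=C)O[Si](C)(C)C
A3 | alternative 1 | 2,4-dihydroxy-6-styrylbenzophenone with ring B and ring C phenols as MOM ethers | O=C(c1ccc(OCOC)c(OC)c1)c1c(O)cc(O)cc1/C=C/c1ccc(OCOC)c(OC)c1
A4 | alternative 1 | 7-hydroxy-4-aryl-5-styrylcoumarin with ring B and ring C phenols as MOM ethers | O=c1cc(-c2ccc(OCOC)c(OC)c2)c2c(/C=C/c3ccc(OCOC)c(OC)c3)cc(O)cc2o1
A5 | alternative 2 | 2-methoxy-4-[3-methoxy-4-(methoxymethoxy)phenyl]-7-methyl-3,4-dihydro-2H,5H-pyrano[4,3-b]pyran-5-one, C4 as in the target, acetal carbon as anomer mixture | COC1C[C@H](c2ccc(OCOC)c(OC)c2)c2c(cc(C)oc2=O)O1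
A6 | alternative 2 | (E)-2-[3-methoxy-4-(methoxymethoxy)phenyl]vinyllithium | [Li]/C=C/c1ccc(OCOC)c(OC)c1
A7 | alternative 2 | 4-aryl-2-methoxy-5-styrylchroman-7-ol with ring B and ring C phenols as MOM ethers, acetal carbon as anomer mixture | COc1cc(/C=C/c2cc(O)cc3c2[C@@H](c2ccc(OCOC)c(OC)c2)CC(OC)O3)ccc1OCOC
A8 | alternative 3 | methyl (E)-3,11-bis[3-methoxy-4-(methoxymethoxy)phenyl]-5,7,9-trioxoundec-10-enoate, C3 of the chain configured as C4 of the target | COC(=O)C[C@H](c1ccc(OCOC)c(OC)c1)CC(=O)CC(=O)CC(=O)/C=C/c1ccc(OCOC)c(OC)c1
A9 | alternative 3 | the target lactone with ring B and ring C phenols as MOM ethers | COc1cc(/C=C/c2cc(O)cc3c2[C@@H](c2ccc(OCOC)c(OC)c2)CC(=O)O3)ccc1OCOC
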